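5 questions stand on 4 ways of running one charge.

| setting | cedar | maple | oak | birch | Wednesday's | Thursday's | Tuesday's | Saturday's |
|---|---|---|---|---|---|---|---|---|
| starting complex | 0.40 M | 0.40 M | 0.40 M | 0.80 M | 0.40 M | 0.40 M | 0.40 M | 0.40 M (fed, over 16.0 h) |
| incoming ligand | 0.24 M | 0.24 M | 0.24 M | 0.24 M | 0.240 M (fed, over 16.0 h) | 0.240 M | 0.240 M | 0.240 M |
| leaving ligand | 0.40 M | 0.20 M | 0.30 M | 0.40 M | 0.400 M | 0.400 M | 0.400 M | 0.400 M |
| remark | run made earlier | run made earlier | run made earlier | run made earlier | a stirred flask in which incoming ligand is dosed at a steady rate over 16.0 h without added volume, worked up at 20 h | a closed flask charged with all of it at once and left for 20 h | a single well-mixed tank run continuously and read at steady state, 20 h in it on average | a stirred flask in which starting complex is dosed at a steady rate over 16.0 h without added volume, worked up at 20 h |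
| time |  |  |  |  | 20 h | 20 h |  | 20 h |

- the set-up with the highest amount of complex with one exchanged at the outlet or at the end, in percent of the starting complex put in ("none" if the first two lie within 2 percentage points) (Wednesday's / Thursday's / Tuesday's / Saturday's / none)
- amount of complex with one exchanged at the outlet or at the end, in percent of the starting complex put in, Wednesday's
- amount of complex with one exchanged at the outlet or at the end, in percent of the starting complex put in, Thursday's
- amount of complex with one exchanged at the outlet or at the end, in percent of the starting complex put in, Tuesday's
- amount of complex with one exchanged at the outlet or at the end, in percent of the starting complex put in, Saturday's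

| run | time / h | complex with one exchanged / % | starting complex / % |
|---|---|---|---|
| cedar | 1.50 | 10.1 | 70.4 |
| cedar | 3.00 | 16.4 | 53.6 |
| cedar | 6.00 | 19.9 | 35.6 |
| cedar | 10.0 | 20.7 | 25.7 |
| cedar | 20.0 | 18.6 | 19.4 |
| maple | 2.00 | 14.0 | 62.4 |
| maple | 5.00 | 19.0 | 39.3 |
| maple | 10.0 | 23.4 | 26.3 |
| maple | 15.0 | 24.0 | 19.3 |
| maple | 20.0 | 23.1 | 16.0 |
| oak | 4.00 | 17.6 | 46.2 |
| oak | 8.00 | 23.0 | 31.5 |
| oak | 12.0 | 22.4 | 23.1 |
| oak | 15.0 | 20.2 | 19.4 |
| oak | 20.0 | 22.0 | 17.2 |
| birch | 4.00 | 13.2 | 34.3 |
| birch | 8.00 | 15.5 | 22.0 |
| birch | 12.0 | 13.2 | 17.5 |
| birch | 15.0 | 14.0 | 12.6 |
| birch | 20.0 | 11.6 | 12.2 |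

(readings scatter by 1 percentage point)

- the stated concentrations are those of everything mixed, before any reaction; amounts are the same in each set-up
- the feed brings no volume worth counting
- the earlier runs were made in a closed, stirred flask

Cedar looks impossible at first. At 20.0 h it reads 80.6% of its starting complex lost, yet its charge of incoming ligand amounts to 60.0% of the starting complex charged. So some starting complex leaves without incoming ligand.

Call the gap the starting complex neither left nor found as complex with one exchanged. At 6.00 h, cedar, with 35.6% of its starting complex left, reads 0.447 of complex with one exchanged per unit of gap; that ratio is the split. At 4.00 h, birch, with 34.3% left, the same charges of both ligands and twice the starting complex, reads 0.251, less than cedar. So the split falls as [starting complex] rises, and here it is taken to follow [incoming ligand]/[starting complex]. The split number, the split per unit of that ratio (a selectivity factor), is 0.745, as read from cedar. The share of turnover found as complex with one exchanged is split/(1 + split).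

Thursday's charge reckons to a split of 0.447. Wednesday's opens with no incoming ligand, so its split starts at nothing. In Saturday's, with a quarter of the starting complex dosed, the split is still 1.04 even if every dosed complex had taken one ligand, which is more than Thursday's opening value. This reckoning ranks Saturday's over Thursday's over Wednesday's, without figures and without Tuesday's.

The forecast gives 13% for Wednesday's, 19% for Thursday's, 14.5% for Tuesday's and 19% for Saturday's, so its best is none, with Saturday's “tied with Thursday within 2 points”. There it differs from this reckoning.

The flask gives 13.8% for Wednesday's, 20.4% for Thursday's, 18.0% for Tuesday's and 23.7% for Saturday's, so Saturday's leads by 3.3 percentage points.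

starting complex + incoming ligand ⇌ leaving ligand + complex with one exchanged (K = 4.50, k = 0.00690 M⁻¹ min⁻¹); complex with one exchanged + incoming ligand ⇌ leaving ligand + complex with two exchanged (K = 1.60, k = 0.00280 M⁻¹ min⁻¹); 2 starting complex → homo dimer (k = 0.00390 M⁻¹ min⁻¹) At 10.0 h, homo dimer, each counted as two, stands at 10.7% in Saturday's against 61.1% in Wednesday's. The contents at that time give a split of 0.881 in Saturday's and 0.699 in Wednesday's.

Wednesday's flask with 0.41 M of incoming ligand, with its [starting complex] and the fraction of its incoming ligand taken as unchanged, reckons to a split of 1.19, and the share then carries 13.8% to a reckoned 18.2%. The computed flask gives 18.1%.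

The data stem from a simulated flask for substances that don't exist, noise included.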